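**Retrosynthetic overview**
1. Target triacid ⇐ triester 19. Ring A is closed last (C4–C5 by palladium-catalysed enolate alkenylation of a ring-B enol triflate, then C4 methylation and C5=C6 reduction); ring B comes from a Dieckmann closure (C5–C6) and alkylation at C10.
2. Ring D ⇐ ketyl–alkyne closure C13–C16 on the ring-C ketone 11.
3. Ring C is not built six-membered: the cyclopentanone of 9 (C13, C8, C9, C11, C12) takes up the exocyclic C14 by a Dowd–Beckwith 1,2-acyl shift, and the C8 radical so formed is propargylated (C8–C15) in the same radical chain.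
4. Enabling feature: the C13 oxygen and the quaternary C8 (common to rings B, C and D) are separated only by the methylene C14, so a C14 radical on C8 beside a C13 carbonyl rearranges to the ring-C ketone with the radical exactly on C8, where C15 must be attached.
5. Order of rings: cyclopentanone (C9 set by asymmetric Michael addition) → C (expansion) → D → B → A.

Key step: step 6

Remark: ent-gibberellane numbering (C-1 to C-20) is used for all intermediates; β is the face of H-5, H-9 and C-15, α the face of C-19, C-20 and C-14; the natural C-6 configuration (C-7 β) is assumed to be the thermodynamically preferred one in the tetracyclic esters.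

Step 1
Reactants: 1 2-iodocyclopent-2-en-1-one; 2 methyl bromoacetate
Product: 4 methyl 2-(5-oxocyclopent-1-en-1-yl)acetate, via bromo(2-methoxy-2-oxoethyl)zinc 3 (not isolated)
Conditions: Zn dust, THF, 40 °C; then 1, Pd2(dba)3 (2 mol %), P(t-Bu)3 (8 mol %), THF, 25 °C
Reagents that add atoms: none
Why: Negishi cross-coupling of a Reformatsky reagent with an α-iodoenone (oxidative addition of zerovalent palladium into C–I, transmetalation from zinc, reductive elimination) should tolerate the enone carbonyl, because zinc ester enolates add only slowly to ketones at 25 °C; no stereocentre is formed.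

Step 2
Reactants: 4 methyl 2-(5-oxocyclopent-1-en-1-yl)acetate; 5 tert-butyl methyl propanedioate
Product: 6 tert-butyl methyl 2-[(1R,2S)-2-(2-methoxy-2-oxoethyl)-3-oxocyclopentyl]propanedioate (both epimers at the malonate carbon)
Conditions: K2CO3 (solid, 0.3 equiv), N-benzylquininium chloride (10 mol %; N-benzylquinidinium chloride instead if the sense of induction is the opposite one), toluene, −20 °C
Reagents that add atoms: none
Why: Michael addition under chiral phase-transfer catalysis: the ammonium–malonate ion pair selects one face of the 2-substituted cyclopentenone and so sets C9 (1R), while C8 is protonated and equilibrated trans to the new malonyl group; the malonate carbon (later C10) stays epimerisable.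

Step 3
Reactants: 6 tert-butyl methyl 2-[(1R,2S)-2-(2-methoxy-2-oxoethyl)-3-oxocyclopentyl]propanedioate
Product: 7 tert-butyl methyl 2-[(1S)-2-(2-methoxy-2-oxoethyl)-3-[(trimethylsilyl)oxy]cyclopent-2-en-1-yl]propanedioate
Conditions: Me3SiCl, Et3N, DMF, 80 °C
Reagents that add atoms: chlorotrimethylsilane, C[Si](C)(C)Cl
Why: Thermodynamic enol silylation should favour the more substituted C13=C8 silyl enol ether over the C13=C12 isomer, which places the nucleophilic carbon at C8; C9 is untouched and the C8 centre is removed on purpose.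

Step 4
Reactants: 7 tert-butyl methyl 2-[(1S)-2-(2-methoxy-2-oxoethyl)-3-[(trimethylsilyl)oxy]cyclopent-2-en-1-yl]propanedioate
Product: 8 tert-butyl methyl 2-[(1R,2S,5R)-1-(2-methoxy-2-oxoethyl)-5-[(trimethylsilyl)oxy]bicyclo[3.1.0]hexan-2-yl]propanedioate
Conditions: Et2Zn, CH2I2 (premixed 1:2), CH2Cl2, −20 to 0 °C
Reagents that add atoms: diiodomethane, ICI
Why: Simmons–Smith cyclopropanation (Furukawa variant) of the electron-rich silyl enol ether is fast and tolerates esters; the carbenoid adds anti to the C9 substituent, and the two new centres (C8, C13) are destroyed again in steps 5 and 6.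

Step 5
Reactants: 8 tert-butyl methyl 2-[(1R,2S,5R)-1-(2-methoxy-2-oxoethyl)-5-[(trimethylsilyl)oxy]bicyclo[3.1.0]hexan-2-yl]propanedioate
Product: 9 tert-butyl methyl 2-[(1S,2S)-2-(iodomethyl)-2-(2-methoxy-2-oxoethyl)-3-oxocyclopentyl]propanedioate
Conditions: N-iodosuccinimide, CH2Cl2, 0 °C, dark
Reagents that add atoms: N-iodosuccinimide, O=C1CCC(=O)N1I
Why: Electrophilic ring opening of a siloxycyclopropane: iodonium attacks the unhindered methylene C14 and the C13–C14 bond breaks with loss of the silyl group, which returns the C13 ketone and leaves CH2I on the quaternary C8; the product has no α-hydrogen on C8 for elimination.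

Step 6
Reactants: 9 tert-butyl methyl 2-[(1S,2S)-2-(iodomethyl)-2-(2-methoxy-2-oxoethyl)-3-oxocyclopentyl]propanedioate; 10 tributyl(propa-1,2-dien-1-yl)stannane
Product: 11 tert-butyl methyl 2-[(1S,2R)-2-(2-methoxy-2-oxoethyl)-4-oxo-2-(prop-2-yn-1-yl)cyclohexyl]propanedioate
Conditions: 10 (3 equiv), AIBN (0.2 equiv, in portions), benzene (0.02 M), 80 °C
Reagents that add atoms: none
Why: Proposed new method: Bu3Sn• abstracts iodine from C14 and the primary C14 radical adds 3-exo-trig to the C13 carbonyl carbon; the cyclopropyloxy radical opens by β-scission of the C13–C8 bond (net 1,2-acyl shift), so that the cyclopentanone C13–C8–C9–C11–C12 takes up C14 and becomes the six-membered ring C with a tertiary radical on C8, which adds to the CH2 terminus of the allenylstannane, and loss of Bu3Sn• from the β-stannyl vinyl radical (SH2′) leaves the propargyl group C15–C17 on C8 and carries the chain. The closest known reactions are the Dowd–Beckwith ring expansion of α-halomethyl cycloalkanones with Bu3SnH and the Keck-type transfer of a propargyl group from allenylstannanes to alkyl radicals; their union in one chain through an unstabilised tertiary β-keto radical has not been shown. Ring C is closed by ring expansion (3-exo-trig addition to C=O followed by ring-opening β-scission), not by a direct cyclisation. The one new stereocentre, quaternary C8, is controlled by C9: the planar C8 radical is attacked anti to the vicinal malonyl group, which puts C15 trans to C10 and leaves the C6 arm cis to C10, as ring B requires. The step needs the unimolecular acyl shift to outrun bimolecular trapping of the primary radical, which high dilution and the absence of a tin hydride secure, and it needs β-scission towards C8 rather than reversion, which formation of the tertiary radical secures; the ester carbonyls are much poorer radical acceptors than the ketone.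

Step 7
Reactants: 11 tert-butyl methyl 2-[(1S,2R)-2-(2-methoxy-2-oxoethyl)-4-oxo-2-(prop-2-yn-1-yl)cyclohexyl]propanedioate
Product: 12 tert-butyl methyl 2-[(1R,2S,5S)-5-hydroxy-1-(2-methoxy-2-oxoethyl)-6-methylidenebicyclo[3.2.1]octan-2-yl]propanedioate
Conditions: SmI2 (2.5 equiv), HMPA, t-BuOH, THF, 0 °C
Reagents that add atoms: none
Why: Ketyl–alkyne radical cyclisation (5-exo-dig): the C13 ketyl adds to C16 of the propargyl group held axial on C8 and the vinyl radical is reduced and protonated to the exocyclic methylene, closing ring D; the bridgehead C13 alcohol can form only in the configuration that spans C8, and esters are inert to divalent samarium here.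

Step 8
Reactants: 12 tert-butyl methyl 2-[(1R,2S,5S)-5-hydroxy-1-(2-methoxy-2-oxoethyl)-6-methylidenebicyclo[3.2.1]octan-2-yl]propanedioate
Product: 13 4-tert-butyl 2-methyl 8-hydroxy-9-methylidene-3-oxotricyclo[6.2.1.0(1,5)]undecane-2,4-dicarboxylate (rings B, C, D; C-8, C-9, C-13 as in the target; C-6 and C-10 enolisable)
Conditions: NaOMe (1.5 equiv), MeOH, 65 °C; AcOH quench
Reagents that add atoms: none
Why: Dieckmann condensation: the C6 ester enolate attacks the methyl ester of the malonate (the tert-butyl ester is too hindered) and closes ring B cis-fused on C8–C9, the equilibrium being drawn to the product as its stabilised β-keto ester enolate; C6 and C10 stay enolisable and are fixed later.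

Step 9
Reactants: 13 4-tert-butyl 2-methyl 8-hydroxy-9-methylidene-3-oxotricyclo[6.2.1.0(1,5)]undecane-2,4-dicarboxylate; 14 methyl 5-bromopentanoate
Product: 15 4-tert-butyl 2-methyl 8-hydroxy-4-(5-methoxy-5-oxopentyl)-9-methylidene-3-oxotricyclo[6.2.1.0(1,5)]undecane-2,4-dicarboxylate (C-10: C-1 β, C-20 ester α)
Conditions: K2CO3 (1.5 equiv), Bu4NI (cat.), DMF, 40 °C
Reagents that add atoms: none
Why: C-alkylation of a β-keto ester enolate: of the two doubly activated positions C10 should react (C6 is neopentylic, next to the quaternary bridgehead C8), and the bromide is attacked from the β-face, anti to the C11 methylene of ring C on the adjacent C9, which sets quaternary C10 with C1 β and the C20 ester α.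

Step 10
Reactants: 15 4-tert-butyl 2-methyl 8-hydroxy-4-(5-methoxy-5-oxopentyl)-9-methylidene-3-oxotricyclo[6.2.1.0(1,5)]undecane-2,4-dicarboxylate
Product: 16 4-tert-butyl 2-methyl 8-hydroxy-4-(5-methoxy-5-oxopentyl)-9-methylidene-3-{[(trifluoromethyl)sulfonyl]oxy}tricyclo[6.2.1.0(1,5)]undec-2-ene-2,4-dicarboxylate
Conditions: KN(SiMe3)2 (1.05 equiv), PhNTf2, THF, −78 to 0 °C
Reagents that add atoms: N-phenylbis(trifluoromethanesulfonimide), O=S(=O)(N(c1ccccc1)S(=O)(=O)C(F)(F)F)C(F)(F)F
Why: Enol triflate formation from the remaining β-keto ester: C10 is now quaternary, so enolisation is possible only towards C6 and O-sulfonylation gives the C5(OTf)=C6 triflate regiospecifically; one equivalent of base does not deprotonate the tertiary C13 alcohol, and no stereocentre is formed.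

Step 11
Reactants: 16 4-tert-butyl 2-methyl 8-hydroxy-4-(5-methoxy-5-oxopentyl)-9-methylidene-3-{[(trifluoromethyl)sulfonyl]oxy}tricyclo[6.2.1.0(1,5)]undec-2-ene-2,4-dicarboxylate
Product: 17 20-tert-butyl 7,19-dimethyl ent-13-hydroxy-18-norgibberella-5,16-diene-7,19,20-trioate (4-H; C-4 epimers)
Conditions: Pd2(dba)3 (5 mol %), P(t-Bu)3 (12 mol %), LiN(SiMe3)2 (3.2 equiv), toluene, 60 °C; NH4Cl work-up
Reagents that add atoms: none
Why: Palladium-catalysed intramolecular α-alkenylation of an ester enolate (oxidative addition of zerovalent palladium into C5–OTf, enolate transmetalation at C4, reductive elimination, six-membered ring A): the tert-butyl ester at C20 cannot be attacked by the C4 enolate in a competing Claisen-type condensation, and the C4 centre formed is epimerisable and is reset in step 12.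

Step 12
Reactants: 17 20-tert-butyl 7,19-dimethyl ent-13-hydroxy-18-norgibberella-5,16-diene-7,19,20-trioate
Product: 18 20-tert-butyl 7,19-dimethyl ent-13-hydroxygibberella-5,16-diene-7,19,20-trioate
Conditions: LiN(SiMe3)2 (2.2 equiv), THF, DMPU, −78 °C; MeI, −78 to −20 °C
Reagents that add atoms: iodomethane, CI
Why: C-alkylation of an extended ester enolate: the C4 dienolate should react with MeI at C4, its less hindered terminus (C6 is flanked by quaternary C8), and from the β-face because the axial C20 ester on C10 blocks the α-face, so the methyl ends β (equatorial) and the C19 ester α (axial).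

Step 13
Reactants: 18 20-tert-butyl 7,19-dimethyl ent-13-hydroxygibberella-5,16-diene-7,19,20-trioate
Product: 19 20-tert-butyl 7,19-dimethyl ent-13-hydroxygibberell-16-ene-7,19,20-trioate
Conditions: SmI2 (5 equiv), HMPA, MeOH, THF, 0 °C; then NaOMe (0.2 equiv), MeOH, 25 °C
Reagents that add atoms: none
Why: Conjugate reduction of the α,β-unsaturated ester by SmI2 (electron transfer, protonation at C5, then at C6): C5 should be protonated from the β-face because the axial esters on C4 and C10 shield the α-face, giving the trans A/B fusion, and C6 is then equilibrated by NaOMe to the epimer with the C7 ester β, trans to C4; the 16-methylene is not reduced by electron transfer.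

Step 14
Reactants: 19 20-tert-butyl 7,19-dimethyl ent-13-hydroxygibberell-16-ene-7,19,20-trioate
Product: 20 ent-13-hydroxygibberell-16-ene-7,19,20-trioic acid 20-tert-butyl ester
Conditions: NaSEt (8 equiv), DMF, 90 °C; then 1 M HCl, 0 °C (pH 3)
Reagents that add atoms: none
Why: SN2 demethylation of the two methyl esters by thiolate at the methyl carbon avoids attack at the hindered C19 carbonyl and leaves the tert-butyl ester, the tertiary alcohol and the exocyclic alkene untouched; no stereocentre is affected.

Step 15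
Reactants: 20 ent-13-hydroxygibberell-16-ene-7,19,20-trioic acid 20-tert-butyl ester
Product: 22 ent-13-hydroxygibberell-16-ene-7,19,20-trioic acid (the target gibberellin), via tetrakis(trimethylsilyl) derivative 21 (not isolated)
Conditions: Me3SiOTf (6 equiv), 2,6-lutidine (8 equiv), CH2Cl2, 0 °C; then H2O, THF, citric acid
Reagents that add atoms: none
Why: Silyl triflate-mediated cleavage of the tert-butyl ester (O-silylation, loss of the tert-butyl cation as isobutene) runs under buffered, non-protic conditions that spare the acid-sensitive C13-hydroxy/C16-methylene unit; aqueous work-up hydrolyses the silyl esters and silyl ether of 21 to the triacid.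

**Compound list**
1 | 2-iodocyclopent-2-en-1-one | O=C1CCC=C1I | starting material
2 | methyl bromoacetate | COC(=O)CBr | starting material
3 | bromo(2-methoxy-2-oxoethyl)zinc | COC(=O)C[Zn]Br | intermediate
4 | methyl 2-(5-oxocyclopent-1-en-1-yl)acetate | COC(=O)CC1=CCCC1=O | intermediate
5 | tert-butyl methyl propanedioate | COC(=O)CC(=O)OC(C)(C)C | starting material
6 | tert-butyl methyl 2-[(1R,2S)-2-(2-methoxy-2-oxoethyl)-3-oxocyclopentyl]propanedioate (malonate carbon unassigned) | O=C1CC[C@@H](C(C(=O)OC)C(=O)OC(C)(C)C)[C@@H]1CC(=O)OC | intermediate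
7 | tert-butyl methyl 2-[(1S)-2-(2-methoxy-2-oxoethyl)-3-[(trimethylsilyl)oxy]cyclopent-2-en-1-yl]propanedioate | COC(=O)CC1=C(O[Si](C)(C)C)CC[C@H]1C(C(=O)OC)C(=O)OC(C)(C)C | intermediate
8 | tert-butyl methyl 2-[(1R,2S,5R)-1-(2-methoxy-2-oxoethyl)-5-[(trimethylsilyl)oxy]bicyclo[3.1.0]hexan-2-yl]propanedioate | COC(=O)C[C@@]12C[C@]1(O[Si](C)(C)C)CC[C@H]2C(C(=O)OC)C(=O)OC(C)(C)C | intermediate
9 | tert-butyl methyl 2-[(1S,2S)-2-(iodomethyl)-2-(2-methoxy-2-oxoethyl)-3-oxocyclopentyl]propanedioate | COC(=O)C[C@@]1(CI)C(=O)CC[C@H]1C(C(=O)OC)C(=O)OC(C)(C)C | intermediate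
10 | tributyl(propa-1,2-dien-1-yl)stannane | C=C=C[Sn](CCCC)(CCCC)CCCC | starting material
11 | tert-butyl methyl 2-[(1S,2R)-2-(2-methoxy-2-oxoethyl)-4-oxo-2-(prop-2-yn-1-yl)cyclohexyl]propanedioate | C#CC[C@]1(CC(=O)OC)CC(=O)CC[C@H]1C(C(=O)OC)C(=O)OC(C)(C)C | intermediate
12 | tert-butyl methyl 2-[(1R,2S,5S)-5-hydroxy-1-(2-methoxy-2-oxoethyl)-6-methylidenebicyclo[3.2.1]octan-2-yl]propanedioate | C=C1C[C@]2(CC(=O)OC)C[C@@]1(O)CC[C@H]2C(C(=O)OC)C(=O)OC(C)(C)C | intermediate
13 | 4-tert-butyl 2-methyl 8-hydroxy-9-methylidene-3-oxotricyclo[6.2.1.0(1,5)]undecane-2,4-dicarboxylate (C-8, C-9, C-13 as in the target; C-6, C-10 unassigned) | C=C1C[C@]23C[C@@]1(O)CC[C@H]2C(C(=O)OC(C)(C)C)C(=O)C3C(=O)OC | intermediate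
14 | methyl 5-bromopentanoate | COC(=O)CCCCBr | starting material
15 | 4-tert-butyl 2-methyl 8-hydroxy-4-(5-methoxy-5-oxopentyl)-9-methylidene-3-oxotricyclo[6.2.1.0(1,5)]undecane-2,4-dicarboxylate (C-10 as in the target; C-6 unassigned) | C=C1C[C@]23C[C@@]1(O)CC[C@H]2[C@@](CCCCC(=O)OC)(C(=O)OC(C)(C)C)C(=O)C3C(=O)OC | intermediate
16 | 4-tert-butyl 2-methyl 8-hydroxy-4-(5-methoxy-5-oxopentyl)-9-methylidene-3-{[(trifluoromethyl)sulfonyl]oxy}tricyclo[6.2.1.0(1,5)]undec-2-ene-2,4-dicarboxylate | C=C1C[C@]23C[C@@]1(O)CC[C@H]2[C@@](CCCCC(=O)OC)(C(=O)OC(C)(C)C)C(OS(=O)(=O)C(F)(F)F)=C3C(=O)OC | intermediate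
17 | 20-tert-butyl 7,19-dimethyl ent-13-hydroxy-18-norgibberella-5,16-diene-7,19,20-trioate (C-4 unassigned) | C=C1C[C@]23C[C@@]1(O)CC[C@H]2[C@]1(C(=O)OC(C)(C)C)CCCC(C(=O)OC)C1=C3C(=O)OC | intermediate
18 | 20-tert-butyl 7,19-dimethyl ent-13-hydroxygibberella-5,16-diene-7,19,20-trioate | C=C1C[C@]23C[C@@]1(O)CC[C@H]2[C@]1(C(=O)OC(C)(C)C)CCC[C@@](C)(C(=O)OC)C1=C3C(=O)OC | intermediate
19 | 20-tert-butyl 7,19-dimethyl ent-13-hydroxygibberell-16-ene-7,19,20-trioate | C=C1C[C@]23C[C@@]1(O)CC[C@H]2[C@]1(C(=O)OC(C)(C)C)CCC[C@@](C)(C(=O)OC)[C@H]1[C@@H]3C(=O)OC | intermediate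
20 | ent-13-hydroxygibberell-16-ene-7,19,20-trioic acid 20-tert-butyl ester | C=C1C[C@]23C[C@@]1(O)CC[C@H]2[C@]1(C(=O)OC(C)(C)C)CCC[C@@](C)(C(=O)O)[C@H]1[C@@H]3C(=O)O | intermediate
21 | tris(trimethylsilyl) ent-13-[(trimethylsilyl)oxy]gibberell-16-ene-7,19,20-trioate | C=C1C[C@]23C[C@@]1(O[Si](C)(C)C)CC[C@H]2[C@]1(C(=O)O[Si](C)(C)C)CCC[C@@](C)(C(=O)O[Si](C)(C)C)[C@H]1[C@@H]3C(=O)O[Si](C)(C)C | intermediate
22 | ent-13-hydroxygibberell-16-ene-7,19,20-trioic acid (the target gibberellin) | C=C1C[C@]23C[C@@]1(O)CC[C@H]2[C@]1(C(=O)O)CCC[C@@](C)(C(=O)O)[C@H]1[C@@H]3C(=O)O | target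

**Step count and risks**
Total steps: 15. Longest linear sequence: 15 steps (1 → 22).

Step 6 (proposed new method). What may go wrong: propargyl transfer to the primary C14 radical before the acyl shift, a short radical chain at the hindered tertiary radical, or attack syn to the C9 substituent. The fallback uses known chemistry, sets out from 8 and comes back at 11. Oxidation of 8 with FeCl3 in DMF at 0 °C (Ito–Saegusa ring expansion) opens the cyclopropane at the C13–C8 bond and should give the ring-expanded β-chloro ketone tert-butyl methyl 2-[(1S)-2-chloro-2-(2-methoxy-2-oxoethyl)-4-oxocyclohexyl]propanedioate F1. NaOAc in MeOH at 65 °C eliminates HCl to the cyclohexenone tert-butyl methyl 2-[(1S)-2-(2-methoxy-2-oxoethyl)-4-oxocyclohex-2-en-1-yl]propanedioate F2. TiCl4-promoted conjugate addition of 10 in CH2Cl2 at −78 °C, anti to the C9 substituent, should then give 11. Ring C is still made by one-carbon ring expansion, but the C8–C15 bond is formed in a polar step.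

Step 11. What may go wrong: slow transmetalation and reductive elimination at the hindered vinylpalladium centre, cleavage of the triflate S–O bond by the amide base, or self-condensation of the ester enolate. The fallback sets out from 13 and comes back at 18. Alkylation of 13 at C10 with 1-bromo-3-chloropropane (K2CO3, DMF) gives 4-tert-butyl 2-methyl 4-(3-chloropropyl)-8-hydroxy-9-methylidene-3-oxotricyclo[6.2.1.0(1,5)]undecane-2,4-dicarboxylate F3. KN(SiMe3)2 and PhNTf2 convert it into the enol triflate 4-tert-butyl 2-methyl 4-(3-chloropropyl)-8-hydroxy-9-methylidene-3-{[(trifluoromethyl)sulfonyl]oxy}tricyclo[6.2.1.0(1,5)]undec-2-ene-2,4-dicarboxylate F4. Negishi coupling of F4 with the Reformatsky reagent made from methyl 2-bromopropanoate and Zn (Pd2(dba)3, P(t-Bu)3, THF) attaches C4 with its methyl and ester groups and gives 4-tert-butyl 2-methyl 4-(3-chloropropyl)-8-hydroxy-3-(1-methoxy-1-oxopropan-2-yl)-9-methylidenetricyclo[6.2.1.0(1,5)]undec-2-ene-2,4-dicarboxylate F5. KN(SiMe3)2 with NaI in THF then closes ring A by intramolecular C-alkylation of the C4 dienolate (C3–C4 bond) and should give 18. A non-basic zinc enolate replaces the lithium enolate, and the ring is closed at the other end of the chain.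

Step 13. What may go wrong: electron transfer to the fully substituted enoate is too slow, or C5 is protonated from the α-face. The fallback sets out from 18 and comes back at 19. Ozonolysis (O3, CH2Cl2–MeOH, −78 °C; Me2S) should cleave only the electron-rich 16-methylene and give 20-tert-butyl 7,19-dimethyl ent-13-hydroxy-16-oxo-17-norgibberell-5-ene-7,19,20-trioate F6. With the methylene masked as the ketone, hydrogen-atom-transfer reduction of the enoate (Mn(dpm)3, dpm = 2,2,6,6-tetramethylheptane-3,5-dionate, PhSiH3, t-BuOOH, i-PrOH) delivers hydrogen to C5 from the open β-face and gives 20-tert-butyl 7,19-dimethyl ent-13-hydroxy-16-oxo-17-norgibberellane-7,19,20-trioate F7. Wittig methylenation (Ph3PCH3Br, KOt-Bu, THF), under which C6 epimers converge, restores C17 and gives 19.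

Further compounds
F1 | step 6 | tert-butyl methyl 2-[(1S)-2-chloro-2-(2-methoxy-2-oxoethyl)-4-oxocyclohexyl]propanedioate | COC(=O)CC1(Cl)CC(=O)CC[C@H]1C(C(=O)OC)C(=O)OC(C)(C)C
F2 | step 6 | tert-butyl methyl 2-[(1S)-2-(2-methoxy-2-oxoethyl)-4-oxocyclohex-2-en-1-yl]propanedioate | COC(=O)CC1=CC(=O)CC[C@H]1C(C(=O)OC)C(=O)OC(C)(C)C
F3 | step 11 | 4-tert-butyl 2-methyl 4-(3-chloropropyl)-8-hydroxy-9-methylidene-3-oxotricyclo[6.2.1.0(1,5)]undecane-2,4-dicarboxylate | C=C1C[C@]23C[C@@]1(O)CC[C@H]2[C@@](CCCCl)(C(=O)OC(C)(C)C)C(=O)C3C(=O)OC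
F4 | step 11 | 4-tert-butyl 2-methyl 4-(3-chloropropyl)-8-hydroxy-9-methylidene-3-{[(trifluoromethyl)sulfonyl]oxy}tricyclo[6.2.1.0(1,5)]undec-2-ene-2,4-dicarboxylate | C=C1C[C@]23C[C@@]1(O)CC[C@H]2[C@@](CCCCl)(C(=O)OC(C)(C)C)C(OS(=O)(=O)C(F)(F)F)=C3C(=O)OC
F5 | step 11 | 4-tert-butyl 2-methyl 4-(3-chloropropyl)-8-hydroxy-3-(1-methoxy-1-oxopropan-2-yl)-9-methylidenetricyclo[6.2.1.0(1,5)]undec-2-ene-2,4-dicarboxylate | C=C1C[C@]23C[C@@]1(O)CC[C@H]2[C@@](CCCCl)(C(=O)OC(C)(C)C)C(C(C)C(=O)OC)=C3C(=O)OC
F6 | step 13 | 20-tert-butyl 7,19-dimethyl ent-13-hydroxy-16-oxo-17-norgibberell-5-ene-7,19,20-trioate | O=C1C[C@]23C[C@@]1(O)CC[C@H]2[C@]1(C(=O)OC(C)(C)C)CCC[C@@](C)(C(=O)OC)C1=C3C(=O)OC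
F7 | step 13 | 20-tert-butyl 7,19-dimethyl ent-13-hydroxy-16-oxo-17-norgibberellane-7,19,20-trioate | O=C1C[C@]23C[C@@]1(O)CC[C@H]2[C@]1(C(=O)OC(C)(C)C)CCC[C@@](C)(C(=O)OC)[C@H]1[C@@H]3C(=O)OC
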